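The strategy rests on the 1,3,5-trioxygenated benzene ring of the isoflavone half (ring A, atoms C4a to C8a). Its C8, lodged between the pyranone oxygen O1 and the C7 hydroxyl and para to the C5 oxygen, bears the congested biaryl bond. That ring is not arylated but grown on the aryl group: a thermal benzannulation of 3-ethoxycyclobutenone with an aryl triisopropylsiloxyalkyne should give, in one operation, the 2-aryl-5-ethoxy-3-siloxyphenol with the biaryl bond and three differentiated oxygens in place. The alkyne precursor is methyl 3-ethynyl-4-methoxybenzoate, oxidised to its ynol silyl ether. The isoflavone pyranone and then the flavone are closed afterwards, and one BCl3 step frees the three masked hydroxyls.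

Key step: step 4

Remark on the chemistry: the biaryl axis at C8 of the isoflavone has three ortho substituents, but the structure defines no axial configuration, so the target is treated as a single achiral compound and no step has to control the axis.

Step 1
Reactants: 1 methyl 3-iodo-4-methoxybenzoate; 2 ethynyltrimethylsilane
Product: 4 methyl 3-ethynyl-4-methoxybenzoate, via silylalkyne 3 (not isolated)
Conditions: PdCl2(PPh3)2 (cat.), CuI (cat.), Et3N, THF, rt; filtration through silica and solvent switch; then K2CO3 (cat.), MeOH, rt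
Reagents that add atoms: none
Why: Sonogashira coupling of an aryl iodide is dependable even next to a methoxy group, and carbonate in methanol then cleaves the alkynyl C–Si bond (protodesilylation) while any exchange at the methyl ester is degenerate.

Step 2
Reactants: 4 methyl 3-ethynyl-4-methoxybenzoate
Product: 6 methyl 4-methoxy-3-{[(triisopropylsilyl)oxy]ethynyl}benzoate, via lithium ynolate 5 (not isolated)
Conditions: LiN(SiMe3)2, THF, −78 °C; LiOO-t-Bu (from t-BuOOH and LiN(SiMe3)2), −78 → 0 °C; i-Pr3SiOTf, −78 → 0 °C; cold NaHCO3 work-up, rapid filtration through Et3N-deactivated silica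
Reagents that add atoms: tert-butyl hydroperoxide (used as its lithium salt), CC(C)(C)OO; triisopropylsilyl trifluoromethanesulfonate, CC(C)[Si](C(C)C)(C(C)C)OS(=O)(=O)C(F)(F)F
Why: Electrophilic oxygen transfer from the lithium peroxide to the lithium acetylide gives the ynolate, which the bulky silyl triflate traps on oxygen (acetylide oxidation and O-silylation, the standard entry to siloxyalkynes); the ester has no acidic hydrogen, is deactivated by its para methoxy group, and is kept at or below 0 °C.

Step 3
Reactants: 7 ethoxyacetylene; 8 acetyl chloride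
Product: 10 3-ethoxycyclobut-2-en-1-one, via ketene 9 (not isolated)
Conditions: 8 added slowly to 7 and Et3N, CH2Cl2, 0 °C → rt
Reagents that add atoms: none
Why: Ketene released slowly by dehydrochlorination of acetyl chloride is captured in a [2+2] cycloaddition by the electron-rich ynol ether, whose unsubstituted carbon attacks the ketene carbonyl carbon, so the vinylogous ester forms directly.

Step 4
Reactants: 6 methyl 4-methoxy-3-{[(triisopropylsilyl)oxy]ethynyl}benzoate; 10 3-ethoxycyclobut-2-en-1-one
Product: 15 methyl 3-[4-ethoxy-2-hydroxy-6-(triisopropylsilyloxy)phenyl]-4-methoxybenzoate, via vinylketene 11 (not isolated), via vinylcyclobutenone 12 (not isolated), via dienylketene 13 (not isolated), via cyclohexadienone 14 (not isolated)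
Conditions: toluene (degassed), 80 → 100 °C, 10 in slight excess; then K2CO3, MeOH, 0 °C, short
Reagents that add atoms: none
Why: Danheiser benzannulation: 10 opens in a four-electron conrotatory electrocyclic reaction to vinylketene 11, which adds across the siloxyalkyne in a [2+2] cycloaddition to give 12; a second four-electron opening gives dienylketene 13, a six-electron disrotatory electrocyclization joins the ketene carbon to the terminal methylene (C8a to C4a) to give dienone 14, and tautomerisation gives the phenol. The closest known reaction type is the benzannulation of cyclobutenones with trialkylsiloxyalkynes to resorcinol monosilyl ethers. The only ring closed is the benzenoid ring A, by the pericyclic six-electron closure, after C8a–C8 and C6–C7 were made in the cycloaddition. No stereocentre is created. The step needs a single regiochemistry in the ketene and alkyne union, and the polarisation of the ynol ether secures it: the aryl-bearing carbon, beta to oxygen, is the nucleophilic end and bonds to the ketene carbonyl carbon, so the aryl group ends between the new phenol oxygen and the siloxy oxygen with the ethoxy group para to it. Any product phenol acylated by surplus vinylketene is released by the brief methanolysis.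

Step 5
Reactants: 15 methyl 3-[4-ethoxy-2-hydroxy-6-(triisopropylsilyloxy)phenyl]-4-methoxybenzoate
Product: 16 methyl 3-(4-ethoxy-2,6-dihydroxyphenyl)-4-methoxybenzoate
Conditions: Bu4NF, AcOH, THF, 0 °C
Reagents that add atoms: none
Why: Fluoride cleaves the aryl silyl ether (desilylation), buffered with acetic acid so that the electron-rich resorcinol is not held as an air-sensitive phenoxide, and the product is mirror-symmetric with two equivalent ring CH positions.

Step 6
Reactants: 16 methyl 3-(4-ethoxy-2,6-dihydroxyphenyl)-4-methoxybenzoate; 17 (4-methoxyphenyl)acetic acid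
Product: 19 methyl 3-[5-ethoxy-7-hydroxy-3-(4-methoxyphenyl)-4-oxo-4H-chromen-8-yl]-4-methoxybenzoate, via deoxybenzoin 18 (not isolated)
Conditions: BF3·OEt2, 85 °C; then DMF, MeSO2Cl, 70 °C; aq. NaOAc
Reagents that add atoms: N,N-dimethylformamide, CN(C)C=O
Why: Friedel–Crafts acylation in BF3·OEt2 can only occur at one of the two equivalent ring positions, and the boron-chelated deoxybenzoin is then formylated at its methylene by the iminium reagent from DMF and MeSO2Cl and closes onto the only hydroxyl ortho to the ketone, which lies next to the aryl-bearing carbon, so the 8-aryl isoflavone is the sole possible regioisomer (one-pot deoxybenzoin route to isoflavones).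

Step 7
Reactants: 19 methyl 3-[5-ethoxy-7-hydroxy-3-(4-methoxyphenyl)-4-oxo-4H-chromen-8-yl]-4-methoxybenzoate; 20 1-[2,4-bis(benzyloxy)-6-hydroxyphenyl]ethan-1-one
Product: 21 1-[2,4-bis(benzyloxy)-6-hydroxyphenyl]-3-{3-[5-ethoxy-7-hydroxy-3-(4-methoxyphenyl)-4-oxo-4H-chromen-8-yl]-4-methoxyphenyl}propane-1,3-dione
Conditions: LiN(SiMe3)2 (about 5 equiv), THF, −78 °C → rt; aq. HCl
Reagents that add atoms: none
Why: Crossed Claisen condensation of the lithium dianion of 20 (phenoxide plus methyl ketone enolate) with the non-enolisable methyl ester; the surplus amide base first turns the 7-hydroxyl of 19 into its phenoxide, whose donation into the pyranone carbonyl shields C2 of the isoflavone from conjugate attack, and the diketone stays as its enolate until the acidic quench.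

Step 8
Reactants: 21 1-[2,4-bis(benzyloxy)-6-hydroxyphenyl]-3-{3-[5-ethoxy-7-hydroxy-3-(4-methoxyphenyl)-4-oxo-4H-chromen-8-yl]-4-methoxyphenyl}propane-1,3-dione
Product: 22 8-{5-[5,7-bis(benzyloxy)-4-oxo-4H-chromen-2-yl]-2-methoxyphenyl}-5-ethoxy-7-hydroxy-3-(4-methoxyphenyl)-4H-chromen-4-one
Conditions: AcOH, H2SO4 (cat.), 60 °C
Reagents that add atoms: none
Why: Acid-catalysed cyclodehydration of a 2-hydroxyaryl 1,3-diketone (the closing stage of a Baker–Venkataraman-type flavone synthesis): the chelated phenol adds to the aryl ketone and water is lost, while the isoflavone and the aryl ethers tolerate the mild acid.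

Step 9
Reactants: 22 8-{5-[5,7-bis(benzyloxy)-4-oxo-4H-chromen-2-yl]-2-methoxyphenyl}-5-ethoxy-7-hydroxy-3-(4-methoxyphenyl)-4H-chromen-4-one
Product: 23 8-[5-(5,7-dihydroxy-4-oxo-4H-chromen-2-yl)-2-methoxyphenyl]-5,7-dihydroxy-3-(4-methoxyphenyl)-4H-chromen-4-one (target CNP0117905.0)
Conditions: BCl3 (excess), C6HMe5, CH2Cl2, −78 °C → rt; MeOH quench
Reagents that add atoms: none
Why: Lewis acid dealkylation: BCl3 cleaves the two benzyl ethers, with pentamethylbenzene as a non-basic trap for the benzyl cations, and by chelation to the C4 carbonyl also the peri ethyl ether of the isoflavone, whereas the two anisole methyl ethers have no neighbouring carbonyl and should stay intact.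

Compound list
1 | methyl 3-iodo-4-methoxybenzoate | COC(=O)c1ccc(OC)c(I)c1 | starting material
2 | ethynyltrimethylsilane | C#C[Si](C)(C)C | starting material
3 | methyl 4-methoxy-3-[(trimethylsilyl)ethynyl]benzoate | COC(=O)c1ccc(OC)c(C#C[Si](C)(C)C)c1 | intermediate
4 | methyl 3-ethynyl-4-methoxybenzoate | COC(=O)c1ccc(OC)c(C#C)c1 | intermediate
5 | lithium 2-[2-methoxy-5-(methoxycarbonyl)phenyl]ethynolate | [Li+].[O-]C#Cc1cc(C(=O)OC)ccc1OC | intermediate
6 | methyl 4-methoxy-3-{[(triisopropylsilyl)oxy]ethynyl}benzoate | COC(=O)c1ccc(OC)c(C#CO[Si](C(C)C)(C(C)C)C(C)C)c1 | intermediate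
7 | ethoxyacetylene | CCOC#C | starting material
8 | acetyl chloride | CC(=O)Cl | starting material
9 | ketene | C=C=O | intermediate
10 | 3-ethoxycyclobut-2-en-1-one | CCOC1=CC(=O)C1 | intermediate
11 | 3-ethoxybuta-1,3-dien-1-one (vinylketene) | C=C(OCC)C=C=O | intermediate
12 | methyl 3-[3-(1-ethoxyethenyl)-4-oxo-2-(triisopropylsilyloxy)cyclobut-1-en-1-yl]-4-methoxybenzoate | CCOC(=C)C1C(=O)C(c2cc(C(=O)OC)ccc2OC)=C1O[Si](C(C)C)(C(C)C)C(C)C | intermediate
13 | 5-ethoxy-2-[2-methoxy-5-(methoxycarbonyl)phenyl]-3-(triisopropylsilyloxy)hexa-1,3,5-trien-1-one (dienylketene) | C=C(OCC)C=C(O[Si](C(C)C)(C(C)C)C(C)C)C(=C=O)c1cc(C(=O)OC)ccc1OC | intermediate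
14 | methyl 3-[4-ethoxy-6-oxo-2-(triisopropylsilyloxy)cyclohexa-1,3-dien-1-yl]-4-methoxybenzoate | CCOC1=CC(O[Si](C(C)C)(C(C)C)C(C)C)=C(c2cc(C(=O)OC)ccc2OC)C(=O)C1 | intermediate
15 | methyl 3-[4-ethoxy-2-hydroxy-6-(triisopropylsilyloxy)phenyl]-4-methoxybenzoate | CCOc1cc(O)c(-c2cc(C(=O)OC)ccc2OC)c(O[Si](C(C)C)(C(C)C)C(C)C)c1 | intermediate
16 | methyl 3-(4-ethoxy-2,6-dihydroxyphenyl)-4-methoxybenzoate | CCOc1cc(O)c(-c2cc(C(=O)OC)ccc2OC)c(O)c1 | intermediate
17 | (4-methoxyphenyl)acetic acid | COc1ccc(CC(=O)O)cc1 | starting material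
18 | methyl 3-{4-ethoxy-2,6-dihydroxy-3-[(4-methoxyphenyl)acetyl]phenyl}-4-methoxybenzoate | CCOc1cc(O)c(-c2cc(C(=O)OC)ccc2OC)c(O)c1C(=O)Cc1ccc(OC)cc1 | intermediate
19 | methyl 3-[5-ethoxy-7-hydroxy-3-(4-methoxyphenyl)-4-oxo-4H-chromen-8-yl]-4-methoxybenzoate | CCOc1cc(O)c(-c2cc(C(=O)OC)ccc2OC)c2occ(-c3ccc(OC)cc3)c(=O)c12 | intermediate
20 | 1-[2,4-bis(benzyloxy)-6-hydroxyphenyl]ethan-1-one | CC(=O)c1c(O)cc(OCc2ccccc2)cc1OCc1ccccc1 | starting material
21 | 1-[2,4-bis(benzyloxy)-6-hydroxyphenyl]-3-{3-[5-ethoxy-7-hydroxy-3-(4-methoxyphenyl)-4-oxo-4H-chromen-8-yl]-4-methoxyphenyl}propane-1,3-dione | CCOc1cc(O)c(-c2cc(C(=O)CC(=O)c3c(O)cc(OCc4ccccc4)cc3OCc3ccccc3)ccc2OC)c2occ(-c3ccc(OC)cc3)c(=O)c12 | intermediate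
22 | 8-{5-[5,7-bis(benzyloxy)-4-oxo-4H-chromen-2-yl]-2-methoxyphenyl}-5-ethoxy-7-hydroxy-3-(4-methoxyphenyl)-4H-chromen-4-one | CCOc1cc(O)c(-c2cc(-c3cc(=O)c4c(OCc5ccccc5)cc(OCc5ccccc5)cc4o3)ccc2OC)c2occ(-c3ccc(OC)cc3)c(=O)c12 | intermediate
23 | 8-[5-(5,7-dihydroxy-4-oxo-4H-chromen-2-yl)-2-methoxyphenyl]-5,7-dihydroxy-3-(4-methoxyphenyl)-4H-chromen-4-one (CNP0117905.0) | COc1ccc(-c2coc3c(-c4cc(-c5cc(=O)c6c(O)cc(O)cc6o5)ccc4OC)c(O)cc(O)c3c2=O)cc1 | target

Total step count: 9
Longest linear sequence: 8 steps (steps 1, 2, 4, 5, 6, 7, 8, 9); step 3 is a one-step side branch.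

Steps most likely to fail

1. Step 4 (benzannulation). The electrocyclic opening of the vinylogous ester 10 may need temperatures at which the alkoxy vinylketene oligomerises, or at which it is captured by the product phenol faster than it adds to the ortho-substituted aryl siloxyalkyne. The siloxyalkyne may also rearrange on long heating. The fallback sets out from 1 and comes back at 16; it makes the biaryl bond by Suzuki–Miyaura coupling and leaves ring A as a bought benzene ring. 5-Ethoxybenzene-1,3-diol F1 (bought, or from phloroglucinol with EtOH and HCl) is converted with MOMCl and i-Pr2NEt into 1-ethoxy-3,5-bis(methoxymethoxy)benzene F2. Lithiation with n-BuLi between the two acetal oxygens and a quench with i-PrOBpin give the aryl pinacol boronate F3. Coupling with 1 (Pd(OAc)2, SPhos, K3PO4, toluene and water, 90 °C) gives the biaryl bis-acetal F4, and HCl in MeOH frees both phenols to give 16.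

2. Step 2 (siloxyalkyne). The lithium acetylide or the ynolate may add to the methyl ester of a second molecule, or the oxygen transfer may stay incomplete, so that the material is lost to oligomers. The fallback sets out from 2 and comes back at 15; it carries a bromide through the sensitive steps and introduces the ester carbon only after the benzannulation. 4-Bromo-2-iodo-1-methoxybenzene F5 (bought) is coupled at its iodide with 2 under the conditions of step 1 to give silylalkyne F6 and, after K2CO3 in MeOH, 4-bromo-2-ethynyl-1-methoxybenzene F7. The oxidation and silylation of step 2, now with no electrophile on the ring, give the bromoaryl siloxyalkyne F8. Benzannulation with 10 as in step 4 gives the bromoaryl siloxyphenol F9, and palladium-catalysed methoxycarbonylation (Pd(OAc)2, Xantphos, CO at 1 atm, MeOH, Et3N, 70 °C) turns the bromide into the methyl ester of 15.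

3. Step 7 (Claisen condensation). The enolate or the liberated methoxide may attack C2 of the isoflavone and open the pyranone, or acylation by the electron-rich ester may be too slow to compete. The fallback sets out from 16 and comes back at 22; it reverses the order of the two pyranone closures so that no isoflavone meets the enolate. Claisen condensation of 16 (as its bis-phenoxide) with the dianion of 20 and LiN(SiMe3)2 gives the diketone F10, and AcOH with catalytic H2SO4 closes it to the flavone F11. Hoesch acylation of the free resorcinol ring, the only ring nucleophilic enough, with (4-methoxyphenyl)acetonitrile F12 (bought) under ZnCl2 and HCl in Et2O at 0 °C gives the ketiminium chloride F13, which hot water hydrolyses to the deoxybenzoin F14. Triethyl orthoformate with piperidine in pyridine then closes the isoflavone pyranone to give 22.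

Further compounds
F1 | step 4 | 5-ethoxybenzene-1,3-diol | CCOc1cc(O)cc(O)c1
F2 | step 4 | 1-ethoxy-3,5-bis(methoxymethoxy)benzene | CCOc1cc(OCOC)cc(OCOC)c1
F3 | step 4 | 2-[4-ethoxy-2,6-bis(methoxymethoxy)phenyl]-4,4,5,5-tetramethyl-1,3,2-dioxaborolane | CCOc1cc(OCOC)c(B2OC(C)(C)C(C)(C)O2)c(OCOC)c1
F4 | step 4 | methyl 3-[4-ethoxy-2,6-bis(methoxymethoxy)phenyl]-4-methoxybenzoate | CCOc1cc(OCOC)c(-c2cc(C(=O)OC)ccc2OC)c(OCOC)c1
F5 | step 2 | 4-bromo-2-iodo-1-methoxybenzene | COc1ccc(Br)cc1I
F6 | step 2 | [(5-bromo-2-methoxyphenyl)ethynyl]trimethylsilane | COc1ccc(Br)cc1C#C[Si](C)(C)C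
F7 | step 2 | 4-bromo-2-ethynyl-1-methoxybenzene | COc1ccc(Br)cc1C#C
F8 | step 2 | {[(5-bromo-2-methoxyphenyl)ethynyl]oxy}triisopropylsilane | COc1ccc(Br)cc1C#CO[Si](C(C)C)(C(C)C)C(C)C
F9 | step 2 | 2-(5-bromo-2-methoxyphenyl)-5-ethoxy-3-(triisopropylsilyloxy)phenol | CCOc1cc(O)c(-c2cc(Br)ccc2OC)c(O[Si](C(C)C)(C(C)C)C(C)C)c1
F10 | step 7 | 1-[2,4-bis(benzyloxy)-6-hydroxyphenyl]-3-[3-(4-ethoxy-2,6-dihydroxyphenyl)-4-methoxyphenyl]propane-1,3-dione | CCOc1cc(O)c(-c2cc(C(=O)CC(=O)c3c(O)cc(OCc4ccccc4)cc3OCc3ccccc3)ccc2OC)c(O)c1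
F11 | step 7 | 5,7-bis(benzyloxy)-2-[3-(4-ethoxy-2,6-dihydroxyphenyl)-4-methoxyphenyl]-4H-chromen-4-one | CCOc1cc(O)c(-c2cc(-c3cc(=O)c4c(OCc5ccccc5)cc(OCc5ccccc5)cc4o3)ccc2OC)c(O)c1
F12 | step 7 | (4-methoxyphenyl)acetonitrile | COc1ccc(CC#N)cc1
F13 | step 7 | 1-{3-[5-(5,7-bis(benzyloxy)-4-oxo-4H-chromen-2-yl)-2-methoxyphenyl]-6-ethoxy-2,4-dihydroxyphenyl}-2-(4-methoxyphenyl)ethan-1-iminium chloride | CCOc1cc(O)c(-c2cc(-c3cc(=O)c4c(OCc5ccccc5)cc(OCc5ccccc5)cc4o3)ccc2OC)c(O)c1C(=[NH2+])Cc1ccc(OC)cc1.[Cl-]
F14 | step 7 | 5,7-bis(benzyloxy)-2-(3-{4-ethoxy-2,6-dihydroxy-3-[(4-methoxyphenyl)acetyl]phenyl}-4-methoxyphenyl)-4H-chromen-4-one | CCOc1cc(O)c(-c2cc(-c3cc(=O)c4c(OCc5ccccc5)cc(OCc5ccccc5)cc4o3)ccc2OC)c(O)c1C(=O)Cc1ccc(OC)cc1
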